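**Strategy.** The route rests on disconnecting the C16–C17 bond (numbering: C1 = lactone carbonyl, C24 = carboxyl carbon). The hydroxymethyl carbon on C16 is read as a latent acyl group, so that C16, flanked by it and the C14=C15 alkene, becomes the α-carbon of a β,γ-unsaturated dienoyl imide. Its boron (Z)-enolate, carrying the whole C1–C16 portion with the dihydropyranone ring masked as a lactol ethyl acetal, undergoes an auxiliary-controlled syn-aldol addition to the C17 aldehyde of the C17–C24 fragment. One operation joins the halves and fixes C16; the C17 carbinol is later oxidised to the ketone and the acyl group reduced to the hydroxymethyl group.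

Key step: step 25

Remark 1: atoms are numbered as in the natural product; the hydroxymethyl carbon on C16 is called C16a.
Remark 2 (assumption): the lactol acetal carbon C1 is carried as a mixture of epimers and left undefined in the SMILES; this is of no consequence because C1 ends as the lactone carbonyl.

**Ring building block (C1–C7)**

Step 1
Reactants: 1 3-(triisopropylsilyl)prop-2-ynal; 2 (Z)-crotylboronic acid pinacol ester
Product: 4 (3R,4S)-4-methyl-1-(triisopropylsilyl)hex-5-en-1-yn-3-ol, via pinacol borate ester 3 (not isolated)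
Conditions: (R)-TRIP phosphoric acid (5 mol%), 4 Å MS, toluene, −30 °C; aq. NaHCO3 work-up
Reagents that add atoms: none
Why: Chiral phosphoric acid-catalysed crotylboration through a closed chair transition state, in which the (Z)-crotyl geometry should give the syn C4/C5 relationship and the (R)-configured catalyst is expected to direct addition to the Re face of the ynal, setting both ring stereocentres.

Step 2
Reactants: 4 homoallylic propargylic alcohol; 5 acrolein diethyl acetal
Product: 6 mixed ethyl acetal of 4 with acrolein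
Conditions: PPTS (cat.), toluene, 40 °C, reduced pressure
Reagents that add atoms: none
Why: Acid-catalysed transacetalisation, driven by removal of ethanol, should attach the second vinyl group without touching the stereocentres.

Step 3
Reactants: 6 mixed acetal
Product: 7 (2R,3S)-6-ethoxy-3-methyl-2-[(triisopropylsilyl)ethynyl]-3,6-dihydro-2H-pyran
Conditions: second-generation Grubbs catalyst RuCl2(H2IMes)(PCy3)(=CHPh) (5 mol%), CH2Cl2, 40 °C
Reagents that add atoms: none
Why: Ring-closing metathesis of the two terminal vinyl groups should close the six-membered dihydropyran, the bulky silyl-capped alkyne staying out of enyne metathesis.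

Step 4
Reactants: 7 silylalkynyl dihydropyran
Product: 8 (2R,3S)-6-ethoxy-2-ethynyl-3-methyl-3,6-dihydro-2H-pyran
Conditions: TBAF, THF, 0 °C
Reagents that add atoms: none
Why: Fluoride-induced protodesilylation of the alkynylsilane should free the terminal alkyne, the acetal being inert to fluoride.

**C8–C13 building block**

Step 5
Reactants: 9 (S)-4-benzyl-3-propionyloxazolidin-2-one; 10 3-bromo-1-(trimethylsilyl)prop-1-yne
Product: 12 (S)-4-benzyl-3-[(R)-2-methyl-5-(trimethylsilyl)pent-4-ynoyl]oxazolidin-2-one, via sodium (Z)-enolate 11 (not isolated)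
Conditions: NaHMDS, THF, −78 °C; then 10, −78 → −40 °C
Reagents that add atoms: none
Why: Evans asymmetric alkylation, in which the chelated sodium (Z)-enolate is attacked by the propargylic bromide on the face opposite the benzyl group, setting C10 as (R).

Step 6
Reactants: 12 alkylated imide
Product: 13 (R)-2-methyl-5-(trimethylsilyl)pent-4-yn-1-ol
Conditions: LiBH4, MeOH (1 equiv), Et2O, 0 °C
Reagents that add atoms: none
Why: Reductive cleavage of the exocyclic imide carbonyl by LiBH4 should release the primary alcohol without epimerisation.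

Step 7
Reactants: 13 alcohol
Product: 14 (R)-2-methyl-5-(trimethylsilyl)pent-4-ynal
Conditions: Dess–Martin periodinane, pyridine, CH2Cl2, 0 °C → rt (used directly)
Reagents that add atoms: none
Why: Dess–Martin oxidation under buffered conditions should give the α-chiral aldehyde without loss of configuration.

Step 8
Reactants: 14 aldehyde
Product: 15 (R)-(6,6-dibromo-4-methylhex-5-en-1-yn-1-yl)trimethylsilane
Conditions: CBr4, PPh3, 2,6-lutidine, CH2Cl2, 0 °C
Reagents that add atoms: carbon tetrabromide BrC(Br)(Br)Br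
Why: Corey–Fuchs dibromo-olefination (Wittig reaction of the dibromomethylene ylide) converts the aldehyde carbon C9 into the 1,1-dibromoalkene that carries C8.

Step 9
Reactants: 15 dibromoalkene
Product: 16 (R,Z)-(6-bromo-4-methyloct-5-en-1-yn-1-yl)trimethylsilane
Conditions: Et2Zn, PdCl2(DPEphos) (5 mol%), THF, 0 °C → rt
Reagents that add atoms: diethylzinc CC[Zn]CC
Why: Negishi trans-selective monoalkylation of a 1,1-dibromoalkene, in which oxidative addition occurs at the less hindered carbon–bromine bond trans to the alkyl chain, places ethyl trans to C10 and leaves the bromide cis to C10.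

**Assembly of the C1–C16 imide**

Step 10
Reactants: 8 ring alkyne; 16 (Z)-alkenyl bromide
Product: 19 (2S,3S)-6-ethoxy-2-[(1E,3Z,5R)-3-ethyl-5-methyl-8-(trimethylsilyl)octa-1,3-dien-7-yn-1-yl]-3-methyl-3,6-dihydro-2H-pyran, via alkenylzirconocene chloride 17 (not isolated), via alkenylzinc chloride 18 (not isolated)
Conditions: Cp2Zr(H)Cl, THF, rt; ZnCl2, 0 °C; then 16, Pd(P(t-Bu)3)2 (5 mol%), THF, rt
Reagents that add atoms: none
Why: Syn hydrozirconation of the terminal alkyne, zirconium-to-zinc transmetalation and Negishi alkenyl–alkenyl coupling with retention at both partners should give the (6E,8Z)-diene.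

Step 11
Reactants: 19 silylated dienyne
Product: 20 (2S,3S)-6-ethoxy-2-[(1E,3Z,5R)-3-ethyl-5-methylocta-1,3-dien-7-yn-1-yl]-3-methyl-3,6-dihydro-2H-pyran
Conditions: K2CO3 (cat.), MeOH, rt
Reagents that add atoms: none
Why: Base-catalysed methanolysis of the alkynyl–silicon bond frees the C12–C13 alkyne, the acetal being stable to base.

Step 12
Reactants: 21 pent-3-yn-1-ol
Product: 23 (E)-4-iodopent-3-en-1-ol, via bis-zirconium alkenyl alkoxide 22 (not isolated)
Conditions: Cp2Zr(H)Cl (2.5 equiv), THF, rt → 40 °C; then I2, 0 °C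
Reagents that add atoms: iodine II
Why: Hydrozirconation–iodination, in which syn addition places zirconium on the less hindered methyl-bearing alkyne carbon (equilibration with excess reagent) and iodinolysis proceeds with retention, should give the (E)-iodide.

Step 13
Reactants: 23 iodo alcohol
Product: 24 (E)-4-iodopent-3-enoic acid
Conditions: TEMPO (cat.), PhI(OAc)2, MeCN/H2O, rt
Reagents that add atoms: water O
Why: Nitroxyl-catalysed oxidation of the primary alcohol through the aldehyde hydrate should give the acid under near-neutral conditions that do not move the β,γ-double bond into conjugation.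

Step 14
Reactants: 24 iodo acid; 25 (R)-4-benzyloxazolidin-2-one
Product: 27 (R)-4-benzyl-3-[(E)-4-iodopent-3-enoyl]oxazolidin-2-one, via mixed pivalic anhydride 26 (not isolated)
Conditions: PivCl, Et3N, THF, −20 °C; then LiCl, 25, −20 °C → rt
Reagents that add atoms: none
Why: N-Acylation of the oxazolidinone through the mixed anhydride under LiCl/amine activation avoids strong base and should keep the β,γ-alkene in place.

Step 15
Reactants: 20 terminal alkyne; 27 alkenyl iodide imide
Product: 30 (R)-4-benzyl-3-[(3E,5E,8R,9Z,11E)-10-ethyl-12-[(2S,3S)-6-ethoxy-3-methyl-3,6-dihydro-2H-pyran-2-yl]-4,8-dimethyldodeca-3,5,9,11-tetraenoyl]oxazolidin-2-one, via alkenylzirconocene chloride 28 (not isolated), via alkenylzinc chloride 29 (not isolated)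
Conditions: Cp2Zr(H)Cl, THF, rt; ZnCl2, 0 °C; then 27, Pd(PPh3)4 (5 mol%), THF, rt
Reagents that add atoms: none
Why: Chemoselective hydrozirconation of the terminal alkyne followed by Negishi coupling with retention forms the C13–C14 bond and the (12E,14E)-diene under neutral conditions tolerated by the acidic imide methylene.

**C17–C24 aldehyde**

Step 16
Reactants: 31 (R)-3-bromo-2-methylpropan-1-ol
Product: 32 (R)-(3-bromo-2-methylpropoxy)(tert-butyl)diphenylsilane
Conditions: TBDPSCl, imidazole, DMF, rt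
Reagents that add atoms: tert-butyl(chloro)diphenylsilane CC(C)(C)[Si](Cl)(c1ccccc1)c1ccccc1
Why: Standard silylation protects the future C19 oxygen with a group that survives acetylide and organoaluminium reagents.

Step 17
Reactants: 32 bromide
Product: 33 (S)-tert-butyl[(2-methylpent-4-yn-1-yl)oxy]diphenylsilane
Conditions: LiC≡CH·H2NCH2CH2NH2, DMSO, rt
Reagents that add atoms: lithium acetylide–ethylenediamine complex [Li+].[C-]#C.NCCN
Why: SN2 displacement of the primary bromide by acetylide installs C22–C23 without involving the C20 stereocentre.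

Step 18
Reactants: 33 terminal alkyne
Product: 35 allyl (S,E)-6-[(tert-butyldiphenylsilyl)oxy]-3,5-dimethylhex-2-enoate, via (E)-alkenyldimethylalane 34 (not isolated)
Conditions: AlMe3, Cp2ZrCl2 (20 mol%), CH2Cl2, 0 °C → rt; then ClCO2CH2CH=CH2, 0 °C → rt
Reagents that add atoms: trimethylaluminium C[Al](C)C; allyl chloroformate C=CCOC(=O)Cl
Why: Negishi zirconium-catalysed carboalumination (syn methyl–aluminium addition, aluminium terminal) followed by acylation of the alkenylalane with retention should give the (22E)-enoate as a single isomer.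

Step 19
Reactants: 35 silyl ether
Product: 36 allyl (S,E)-6-hydroxy-3,5-dimethylhex-2-enoate
Conditions: HF·pyridine, THF, 0 °C → rt
Reagents that add atoms: none
Why: Fluoride-mediated desilylation under non-basic conditions leaves the allyl ester intact.

Step 20
Reactants: 36 alcohol
Product: 37 allyl (S,E)-3,5-dimethyl-6-oxohex-2-enoate
Conditions: Dess–Martin periodinane, pyridine, CH2Cl2, 0 °C (used directly)
Reagents that add atoms: none
Why: Buffered Dess–Martin oxidation should give the α-chiral C19 aldehyde without epimerisation at C20.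

Step 21
Reactants: 9 (S)-4-benzyl-3-propionyloxazolidin-2-one; 37 aldehyde
Product: 40 allyl (2E,5S,6R,7S)-8-[(S)-4-benzyl-2-oxooxazolidin-3-yl]-6-hydroxy-3,5,7-trimethyl-8-oxooct-2-enoate, via dibutylboron (Z)-enolate 38 (not isolated), via dibutylboron aldolate 39 (not isolated)
Conditions: Bu2BOTf, Et3N, CH2Cl2, 0 °C; then 37, −78 → 0 °C; pH 7 buffer, MeOH, H2O2, 0 °C
Reagents that add atoms: none
Why: Evans syn-aldol reaction through a Zimmerman–Traxler chair, in which the (S)-benzyl auxiliary controls the enolate face and sets C18 (S) and C19 (R), overriding the modest intrinsic bias of the α-methyl aldehyde.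

Step 22
Reactants: 40 aldol adduct
Product: 41 allyl (2E,5S,6R,7S)-8-[(S)-4-benzyl-2-oxooxazolidin-3-yl]-3,5,7-trimethyl-8-oxo-6-[(triethylsilyl)oxy]oct-2-enoate
Conditions: TESOTf, 2,6-lutidine, CH2Cl2, −78 °C
Reagents that add atoms: triethylsilyl trifluoromethanesulfonate CC[Si](CC)(CC)OS(=O)(=O)C(F)(F)F
Why: Silyl triflate silylation of the hindered C19 hydroxyl also blocks retro-aldol cleavage in the following steps.

Step 23
Reactants: 41 silylated imide
Product: 42 allyl (2E,5S,6R,7R)-8-hydroxy-3,5,7-trimethyl-6-[(triethylsilyl)oxy]oct-2-enoate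
Conditions: LiBH4, MeOH (1 equiv), THF, 0 °C
Reagents that add atoms: none
Why: LiBH4 should reduce the activated imide carbonyl much faster than the hindered conjugated allyl ester.

Step 24
Reactants: 42 primary alcohol
Product: 43 allyl (2E,5S,6R,7S)-3,5,7-trimethyl-8-oxo-6-[(triethylsilyl)oxy]oct-2-enoate
Conditions: Dess–Martin periodinane, pyridine, CH2Cl2, 0 °C (used directly)
Reagents that add atoms: none
Why: Buffered Dess–Martin oxidation should deliver the C17 aldehyde without epimerising C18.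

**Fragment union and endgame**

Step 25
Reactants: 30 C1–C16 dienoyl imide; 43 C17–C24 aldehyde
Product: 46 C16–C17 syn-aldol adduct (16R,17S), via dibutylboron trienolate 44 (not isolated), via dibutylboron aldolate 45 (not isolated)
Conditions: Bu2BOTf, i-Pr2NEt, CH2Cl2, −78 °C; then 43, −78 → −20 °C; pH 7 buffer, MeOH, H2O2, 0 °C
Reagents that add atoms: none
Why: Soft enolisation of the β,γ-unsaturated imide (boron coordination, amine deprotonation at C16) gives the dibutylboron (Z)-trienolate 44, which adds to aldehyde 43 through a closed Zimmerman–Traxler chair, the closest precedent being the Evans syn-aldol reaction of β,γ-unsaturated N-acyloxazolidinones. No ring is closed; the step forms only the C16–C17 bond. C16 is controlled by the (R)-benzyl auxiliary, which in the dipole-minimised enolate conformation shields one face so that the aldehyde bonds to the face giving the C16 configuration of the target (16R in the adduct, 16S once the acyl carbon is reduced to CH2OH). C17 follows from the (Z)-enolate geometry (syn, 17S) and is reinforced by the anti-Felkin preference of α-methyl aldehydes toward (Z)-enolates and by 1,3-anti induction from the C19 silyloxy group, although this centre is later oxidised. The step needs α-regioselectivity (C16 over the vinylogous C14 and C12 termini), secured by the six-membered boron-bridged transition state, and retention of the C14=C15 (E) geometry, secured by kinetic low-temperature enolisation. It also needs tolerance of the allylic lactol acetal and the allyl ester, which the amine-buffered, short low-temperature exposure to Bu2BOTf should provide.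

Step 26
Reactants: 46 aldol adduct
Product: 47 C16a,C17-diol (16S,17R)
Conditions: LiBH4, MeOH (1 equiv), THF, 0 °C
Reagents that add atoms: none
Why: Hydroxyl-assisted LiBH4 reduction of the imide converts the acyl carbon into the C16 hydroxymethyl group and should spare the allyl enoate, the acetal and the silyl ether.

Step 27
Reactants: 47 diol
Product: 48 C16a-O-triethylsilyl ether of 47
Conditions: TESCl, imidazole, CH2Cl2, −78 → −40 °C
Reagents that add atoms: chlorotriethylsilane CC[Si](CC)(CC)Cl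
Why: The primary hydroxyl should be silylated selectively over the hindered secondary C17 hydroxyl flanked by two branched carbons.

Step 28
Reactants: 48 allyl ester
Product: 49 C24 carboxylic acid
Conditions: Pd(PPh3)4 (5 mol%), morpholine, THF, rt
Reagents that add atoms: none
Why: Tsuji–Trost deallylation (zerovalent palladium ionises the allyl ester, morpholine traps the allyl group) is placed before the lactone is unveiled so that no allylic lactone carbon–oxygen bond is exposed to palladium.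

Step 29
Reactants: 49 C17 carbinol
Product: 50 C17 ketone (16S,18S,19R,20S)
Conditions: Dess–Martin periodinane, pyridine, CH2Cl2, 0 °C
Reagents that add atoms: none
Why: Dess–Martin oxidation under buffered, non-basic conditions should form the β,γ-unsaturated ketone without epimerising C16 or eliminating the β-silyloxy group.

Step 30
Reactants: 50 bis-silyl ether acetal
Product: 51 kazusamycin A lactol
Conditions: aq. HF (48%), MeCN, 0 °C
Reagents that add atoms: water O
Why: Aqueous HF should cleave both triethylsilyl ethers and hydrolyse the allylic ethyl acetal to the lactol in one operation under conditions too mild to enolise the ketone.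

Step 31
Reactants: 51 lactol
Product: 52 kazusamycin A
Conditions: MnO2, CH2Cl2, rt
Reagents that add atoms: none
Why: MnO2 oxidises the allylic lactol to the α,β-unsaturated δ-lactone chemoselectively, the homoallylic primary and the secondary hydroxyl groups not being activated.

**Compound list**

1 | 3-(triisopropylsilyl)prop-2-ynal | O=CC#C[Si](C(C)C)(C(C)C)C(C)C | starting material
2 | (Z)-crotylboronic acid pinacol ester | C/C=C\CB1OC(C)(C)C(C)(C)O1 | starting material
3 | pinacol borate ester of 4 (boron on the C5 oxygen) | CC(C)[Si](C(C)C)(C(C)C)C#C[C@H](OB1OC(C)(C)C(C)(C)O1)[C@@H](C)C=C | intermediate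
4 | (3R,4S)-4-methyl-1-(triisopropylsilyl)hex-5-en-1-yn-3-ol | CC(C)[Si](C(C)C)(C(C)C)C#C[C@H](O)[C@@H](C)C=C | intermediate
5 | acrolein diethyl acetal (3,3-diethoxyprop-1-ene) | C=CC(OCC)OCC | starting material
6 | [(3R,4S)-3-(1-ethoxyallyloxy)-4-methylhex-5-en-1-yn-1-yl]triisopropylsilane (acetal carbon epimers) | C=CC(OCC)O[C@@H](C#C[Si](C(C)C)(C(C)C)C(C)C)[C@@H](C)C=C | intermediate
7 | (2R,3S)-6-ethoxy-3-methyl-2-[(triisopropylsilyl)ethynyl]-3,6-dihydro-2H-pyran (C6 epimers) | CC(C)[Si](C(C)C)(C(C)C)C#C[C@@H]1OC(OCC)C=C[C@@H]1C | intermediate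
8 | (2R,3S)-6-ethoxy-2-ethynyl-3-methyl-3,6-dihydro-2H-pyran (C6 epimers) | C#C[C@@H]1OC(OCC)C=C[C@@H]1C | intermediate
9 | (S)-4-benzyl-3-propionyloxazolidin-2-one | CCC(=O)N1[C@@H](Cc2ccccc2)COC1=O | starting material
10 | 3-bromo-1-(trimethylsilyl)prop-1-yne | C[Si](C)(C)C#CCBr | starting material
11 | sodium (Z)-enolate of 9 | C/C=C(\[O-])N1[C@@H](Cc2ccccc2)COC1=O.[Na+] | intermediate
12 | (S)-4-benzyl-3-[(R)-2-methyl-5-(trimethylsilyl)pent-4-ynoyl]oxazolidin-2-one | C[C@H](CC#C[Si](C)(C)C)C(=O)N1[C@@H](Cc2ccccc2)COC1=O | intermediate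
13 | (R)-2-methyl-5-(trimethylsilyl)pent-4-yn-1-ol | C[C@H](CC#C[Si](C)(C)C)CO | intermediate
14 | (R)-2-methyl-5-(trimethylsilyl)pent-4-ynal | C[C@H](CC#C[Si](C)(C)C)C=O | intermediate
15 | (R)-(6,6-dibromo-4-methylhex-5-en-1-yn-1-yl)trimethylsilane | C[C@H](CC#C[Si](C)(C)C)C=C(Br)Br | intermediate
16 | (R,Z)-(6-bromo-4-methyloct-5-en-1-yn-1-yl)trimethylsilane | C[C@H](CC#C[Si](C)(C)C)/C=C(/CC)Br | intermediate
17 | (E)-alkenylzirconocene chloride from 8 (Zr on C7, ring stereocentres unchanged) | Cl[Zr](/C=C/[C@@H]1OC(OCC)C=C[C@@H]1C)(C1C=CC=C1)C1C=CC=C1 | intermediate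
18 | (E)-alkenylzinc chloride from 17 (Zn on C7) | Cl[Zn]/C=C/[C@@H]1OC(OCC)C=C[C@@H]1C | intermediate
19 | (2S,3S)-6-ethoxy-2-[(1E,3Z,5R)-3-ethyl-5-methyl-8-(trimethylsilyl)octa-1,3-dien-7-yn-1-yl]-3-methyl-3,6-dihydro-2H-pyran | CCC(=C/[C@H](C)CC#C[Si](C)(C)C)/C=C/[C@@H]1OC(OCC)C=C[C@@H]1C | intermediate
20 | (2S,3S)-6-ethoxy-2-[(1E,3Z,5R)-3-ethyl-5-methylocta-1,3-dien-7-yn-1-yl]-3-methyl-3,6-dihydro-2H-pyran | CCC(=C/[C@H](C)CC#C)/C=C/[C@@H]1OC(OCC)C=C[C@@H]1C | intermediate
21 | pent-3-yn-1-ol | CC#CCCO | starting material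
22 | bis-zirconium species from 21: zirconocene chloride alkoxide of (E)-4-(chlorozirconocenyl)pent-3-en-1-ol | Cl[Zr](OCC/C=C(\C)[Zr](Cl)(C1C=CC=C1)C1C=CC=C1)(C1C=CC=C1)C1C=CC=C1 | intermediate
23 | (E)-4-iodopent-3-en-1-ol | OCC/C=C(\C)I | intermediate
24 | (E)-4-iodopent-3-enoic acid | OC(=O)C/C=C(\C)I | intermediate
25 | (R)-4-benzyloxazolidin-2-one | O=C1N[C@H](Cc2ccccc2)CO1 | starting material
26 | (E)-4-iodopent-3-enoic pivalic anhydride | CC(C)(C)C(=O)OC(=O)C/C=C(\C)I | intermediate
27 | (R)-4-benzyl-3-[(E)-4-iodopent-3-enoyl]oxazolidin-2-one | O=C(C/C=C(\C)I)N1[C@H](Cc2ccccc2)COC1=O | intermediate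
28 | (E)-alkenylzirconocene chloride from 20 (Zr on C13) | CCC(=C/[C@H](C)C/C=C/[Zr](Cl)(C1C=CC=C1)C1C=CC=C1)/C=C/[C@@H]1OC(OCC)C=C[C@@H]1C | intermediate
29 | (E)-alkenylzinc chloride from 28 (Zn on C13) | CCC(=C/[C@H](C)C/C=C/[Zn]Cl)/C=C/[C@@H]1OC(OCC)C=C[C@@H]1C | intermediate
30 | (R)-4-benzyl-3-[(3E,5E,8R,9Z,11E)-10-ethyl-12-[(2S,3S)-6-ethoxy-3-methyl-3,6-dihydro-2H-pyran-2-yl]-4,8-dimethyldodeca-3,5,9,11-tetraenoyl]oxazolidin-2-one (C1–C16 fragment) | CCC(=C/[C@H](C)C/C=C/C(C)=C/CC(=O)N1[C@H](Cc2ccccc2)COC1=O)/C=C/[C@@H]1OC(OCC)C=C[C@@H]1C | intermediate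
31 | (R)-3-bromo-2-methylpropan-1-ol | C[C@H](CO)CBr | starting material
32 | (R)-(3-bromo-2-methylpropoxy)(tert-butyl)diphenylsilane | C[C@H](CO[Si](c1ccccc1)(c1ccccc1)C(C)(C)C)CBr | intermediate
33 | (S)-tert-butyl[(2-methylpent-4-yn-1-yl)oxy]diphenylsilane | C[C@H](CO[Si](c1ccccc1)(c1ccccc1)C(C)(C)C)CC#C | intermediate
34 | (S,E)-[5-((tert-butyldiphenylsilyl)oxy)-2,4-dimethylpent-1-en-1-yl]dimethylalane | C[C@H](CO[Si](c1ccccc1)(c1ccccc1)C(C)(C)C)C/C(C)=C/[Al](C)C | intermediate
35 | allyl (S,E)-6-[(tert-butyldiphenylsilyl)oxy]-3,5-dimethylhex-2-enoate | C[C@H](CO[Si](c1ccccc1)(c1ccccc1)C(C)(C)C)C/C(C)=C/C(=O)OCC=C | intermediate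
36 | allyl (S,E)-6-hydroxy-3,5-dimethylhex-2-enoate | C[C@H](CO)C/C(C)=C/C(=O)OCC=C | intermediate
37 | allyl (S,E)-3,5-dimethyl-6-oxohex-2-enoate | C[C@H](C=O)C/C(C)=C/C(=O)OCC=C | intermediate
38 | dibutylboron (Z)-enolate of 9 | C/C=C(\OB(CCCC)CCCC)N1[C@@H](Cc2ccccc2)COC1=O | intermediate
39 | dibutylboron aldolate of 40 | O=C(N1[C@@H](Cc2ccccc2)COC1=O)[C@@H](C)[C@H](OB(CCCC)CCCC)[C@@H](C)C/C(C)=C/C(=O)OCC=C | intermediate
40 | allyl (2E,5S,6R,7S)-8-[(S)-4-benzyl-2-oxooxazolidin-3-yl]-6-hydroxy-3,5,7-trimethyl-8-oxooct-2-enoate | O=C(N1[C@@H](Cc2ccccc2)COC1=O)[C@@H](C)[C@H](O)[C@@H](C)C/C(C)=C/C(=O)OCC=C | intermediate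
41 | allyl (2E,5S,6R,7S)-8-[(S)-4-benzyl-2-oxooxazolidin-3-yl]-3,5,7-trimethyl-8-oxo-6-[(triethylsilyl)oxy]oct-2-enoate | O=C(N1[C@@H](Cc2ccccc2)COC1=O)[C@@H](C)[C@H](O[Si](CC)(CC)CC)[C@@H](C)C/C(C)=C/C(=O)OCC=C | intermediate
42 | allyl (2E,5S,6R,7R)-8-hydroxy-3,5,7-trimethyl-6-[(triethylsilyl)oxy]oct-2-enoate | OC[C@@H](C)[C@H](O[Si](CC)(CC)CC)[C@@H](C)C/C(C)=C/C(=O)OCC=C | intermediate
43 | allyl (2E,5S,6R,7S)-3,5,7-trimethyl-8-oxo-6-[(triethylsilyl)oxy]oct-2-enoate (C17–C24 fragment) | O=C[C@@H](C)[C@H](O[Si](CC)(CC)CC)[C@@H](C)C/C(C)=C/C(=O)OCC=C | intermediate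
44 | dibutylboron (Z)-trienolate of 30 | CCC(=C/[C@H](C)C/C=C/C(C)=C/C=C(\OB(CCCC)CCCC)N1[C@H](Cc2ccccc2)COC1=O)/C=C/[C@@H]1OC(OCC)C=C[C@@H]1C | intermediate
45 | dibutylboron aldolate of 46 (boron on the C17 oxygen) | CCC(=C/[C@H](C)C/C=C/C(C)=C/[C@@H](C(=O)N1[C@H](Cc2ccccc2)COC1=O)[C@@H](OB(CCCC)CCCC)[C@@H](C)[C@H](O[Si](CC)(CC)CC)[C@@H](C)C/C(C)=C/C(=O)OCC=C)/C=C/[C@@H]1OC(OCC)C=C[C@@H]1C | intermediate
46 | syn-aldol adduct: C16 carries the N-acyl (R)-4-benzyloxazolidin-2-one carbonyl (C16a), C17–OH free, C19–OTES, C24 allyl ester, C1 ethyl lactol acetal; 4S,5S,10R,16R,17S,18R,19R,20S; 6E,8Z,12E,14E,22E | CCC(=C/[C@H](C)C/C=C/C(C)=C/[C@@H](C(=O)N1[C@H](Cc2ccccc2)COC1=O)[C@@H](O)[C@@H](C)[C@H](O[Si](CC)(CC)CC)[C@@H](C)C/C(C)=C/C(=O)OCC=C)/C=C/[C@@H]1OC(OCC)C=C[C@@H]1C | intermediate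
47 | diol: C16 hydroxymethyl and C17–OH free, otherwise as 46; 4S,5S,10R,16S,17R,18R,19R,20S | CCC(=C/[C@H](C)C/C=C/C(C)=C/[C@@H](CO)[C@@H](O)[C@@H](C)[C@H](O[Si](CC)(CC)CC)[C@@H](C)C/C(C)=C/C(=O)OCC=C)/C=C/[C@@H]1OC(OCC)C=C[C@@H]1C | intermediate
48 | C16a-O-triethylsilyl ether of 47 (C17–OH free) | CCC(=C/[C@H](C)C/C=C/C(C)=C/[C@@H](CO[Si](CC)(CC)CC)[C@@H](O)[C@@H](C)[C@H](O[Si](CC)(CC)CC)[C@@H](C)C/C(C)=C/C(=O)OCC=C)/C=C/[C@@H]1OC(OCC)C=C[C@@H]1C | intermediate
49 | C24 carboxylic acid of 48 | CCC(=C/[C@H](C)C/C=C/C(C)=C/[C@@H](CO[Si](CC)(CC)CC)[C@@H](O)[C@@H](C)[C@H](O[Si](CC)(CC)CC)[C@@H](C)C/C(C)=C/C(=O)O)/C=C/[C@@H]1OC(OCC)C=C[C@@H]1C | intermediate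
50 | C17 ketone: bis-triethylsilyl ether, ethyl lactol acetal, free C24 acid; 4S,5S,10R,16S,18S,19R,20S | CCC(=C/[C@H](C)C/C=C/C(C)=C/[C@@H](CO[Si](CC)(CC)CC)C(=O)[C@@H](C)[C@H](O[Si](CC)(CC)CC)[C@@H](C)C/C(C)=C/C(=O)O)/C=C/[C@@H]1OC(OCC)C=C[C@@H]1C | intermediate
51 | kazusamycin A lactol (C1 hemiacetal, epimers) | CCC(=C/[C@H](C)C/C=C/C(C)=C/[C@@H](CO)C(=O)[C@@H](C)[C@H](O)[C@@H](C)C/C(C)=C/C(=O)O)/C=C/[C@@H]1OC(O)C=C[C@@H]1C | intermediate
52 | kazusamycin A | CCC(=C/[C@H](C)C/C=C/C(C)=C/[C@@H](CO)C(=O)[C@@H](C)[C@H](O)[C@@H](C)C/C(C)=C/C(=O)O)/C=C/[C@@H]1OC(=O)C=C[C@@H]1C | target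

**Step count and risks**

Total step count: 31. Longest linear sequence: 16 steps (steps 16–31, from 31 to 52).

Steps most likely to fail:

1. Step 25. What may go wrong: ionisation of the allylic lactol acetal by the boron triflate, or proton shuffling within the trienolate that erodes the C14=C15 geometry and the facial selectivity, on a substrate carrying the whole left half. The fallback sets out from 27 and 43 and comes back at 46. Imide 27 is enolised (Bu2BOTf, i-Pr2NEt, CH2Cl2, −78 °C) to the dibutylboron (Z)-dienolate of 27 F1, which adds to 43 to give the boron aldolate F2 and, after buffered H2O2 work-up, the syn-aldol alkenyl iodide F3 with the same C16 and C17 configurations. Negishi coupling of F3 with alkenylzinc chloride 29 (excess, Pd(PPh3)4, THF, rt) then forms the C13–C14 bond and should give 46.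

2. Step 10. What may go wrong: slow transmetalation at the hindered α-ethyl alkenylpalladium intermediate, allowing Z-to-E isomerisation and homocoupling. The fallback sets out from 8 (through 17) and 16 and comes back at 19, with the polarity of the partners exchanged. Iodinolysis of 17 (I2, THF, 0 °C) gives (2R,3S)-6-ethoxy-2-[(E)-2-iodovinyl]-3-methyl-3,6-dihydro-2H-pyran F4. Bromine–lithium exchange on 16 (t-BuLi, Et2O, −78 °C) gives the (Z)-alkenyllithium F5, which is quenched with Bu3SnCl to (R,Z)-tributyl[5-methyl-8-(trimethylsilyl)oct-3-en-7-yn-3-yl]stannane F6 with retention. Copper-assisted Stille coupling of F4 with F6 (Pd(PPh3)4, CuI, CsF, DMF, rt) should give 19.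

3. Step 15. What may go wrong: protonation of the alkenylzinc by the doubly activated C16 methylene of 27, or migration of its β,γ-double bond into conjugation during the coupling. The fallback sets out from 29 and 23 and comes back at 30, installing the auxiliary after the coupling. Negishi coupling of 29 with the unprotected iodo alcohol 23 (Pd(OAc)2, SPhos, THF, rt, slow addition) gives (3E,5E,8R,9Z,11E)-10-ethyl-12-[(2S,3S)-6-ethoxy-3-methyl-3,6-dihydro-2H-pyran-2-yl]-4,8-dimethyldodeca-3,5,9,11-tetraen-1-ol F7. Oxidation (TEMPO, PhI(OAc)2, MeCN, pH 7 buffer) gives the corresponding tetraenoic acid F8. Activation with PivCl/Et3N gives the mixed pivalic anhydride F9, which acylates 25 (LiCl, THF) to give 30.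

Further compounds
F1 | step 25 | dibutylboron (Z)-dienolate of 27 | C/C(I)=C\C=C(/OB(CCCC)CCCC)N1[C@H](Cc2ccccc2)COC1=O
F2 | step 25 | dibutylboron aldolate of F3 | C/C(I)=C\[C@@H](C(=O)N1[C@H](Cc2ccccc2)COC1=O)[C@@H](OB(CCCC)CCCC)[C@@H](C)[C@H](O[Si](CC)(CC)CC)[C@@H](C)C/C(C)=C/C(=O)OCC=C
F3 | step 25 | syn-aldol adduct of 27 with 43 (C13–C24 alkenyl iodide, 16R,17S) | C/C(I)=C\[C@@H](C(=O)N1[C@H](Cc2ccccc2)COC1=O)[C@@H](O)[C@@H](C)[C@H](O[Si](CC)(CC)CC)[C@@H](C)C/C(C)=C/C(=O)OCC=C
F4 | step 10 | (2R,3S)-6-ethoxy-2-[(E)-2-iodovinyl]-3-methyl-3,6-dihydro-2H-pyran | I/C=C/[C@@H]1OC(OCC)C=C[C@@H]1C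
F5 | step 10 | (R,E)-[5-methyl-8-(trimethylsilyl)oct-3-en-7-yn-3-yl]lithium | C[C@H](CC#C[Si](C)(C)C)/C=C(/CC)[Li]
F6 | step 10 | (R,Z)-tributyl[5-methyl-8-(trimethylsilyl)oct-3-en-7-yn-3-yl]stannane | C[C@H](CC#C[Si](C)(C)C)/C=C(/CC)[Sn](CCCC)(CCCC)CCCC
F7 | step 15 | (3E,5E,8R,9Z,11E)-10-ethyl-12-[(2S,3S)-6-ethoxy-3-methyl-3,6-dihydro-2H-pyran-2-yl]-4,8-dimethyldodeca-3,5,9,11-tetraen-1-ol | CCC(=C/[C@H](C)C/C=C/C(C)=C/CCO)/C=C/[C@@H]1OC(OCC)C=C[C@@H]1C
F8 | step 15 | (3E,5E,8R,9Z,11E)-10-ethyl-12-[(2S,3S)-6-ethoxy-3-methyl-3,6-dihydro-2H-pyran-2-yl]-4,8-dimethyldodeca-3,5,9,11-tetraenoic acid | CCC(=C/[C@H](C)C/C=C/C(C)=C/CC(=O)O)/C=C/[C@@H]1OC(OCC)C=C[C@@H]1C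
F9 | step 15 | mixed pivalic anhydride of F8 | CCC(=C/[C@H](C)C/C=C/C(C)=C/CC(=O)OC(=O)C(C)(C)C)/C=C/[C@@H]1OC(OCC)C=C[C@@H]1C
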